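**Strategy.** The target is cut between C3 of the styryl-bearing dihydrobenzofuran and C6 of the second benzofuran's benzo ring, an aryl carbon meta to both oxygens and closed to Friedel–Crafts chemistry. A nickel-catalysed decarboxylative arylation joins the N-acyloxyphthalimide of a (2R)-2-aryl-2,3-dihydrobenzofuran-3-carboxylic acid with the arylzinc of the complete second unit. The step exploits the ring-held benzylic C3 beside the aryl-bearing C2: a planar C3 radical erases the old configuration and the C2 aryl group sends the incoming aryl to the trans face. Both acids come from one diazo ester by mirror-image rhodium carbene C–H insertions; global debenzylation ends the route.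

Key step: step 11

Abbreviations: Bn = benzyl; BBn = 4-(benzyloxy)benzyl (CH2C6H4-4-OBn); p-ABSA = 4-acetamidobenzenesulfonyl azide; DIC = N,N'-diisopropylcarbodiimide; dppBz = 1,2-bis(diphenylphosphino)benzene; dtbbpy = 4,4'-di-tert-butyl-2,2'-bipyridine; Rh2(S-PTTL)4 = dirhodium tetrakis[N-phthaloyl-(S)-tert-leucinate], Rh2(R-PTTL)4 = its mirror image. Benzofuran numbering: O1, C2, C3, C3a, C4–C7, C7a.

Assumption: Rh2(S-PTTL)4 is taken to deliver the (2R)-cis insertion product, the sense expected for 2-(arylmethoxy)phenyl diazoacetates. If the sense is reversed on this di-ortho-substituted substrate, the two catalyst antipodes are exchanged between steps 5 and 8.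

**Route**

Step 1
Reactants: 1 4-bromo-2,6-difluorobenzaldehyde; 2 [4-(benzyloxy)phenyl]methanol (two equivalents enter the product)
Product: 3 4-bromo-2,6-bis(OBBn)benzaldehyde
Conditions: 2 (2.2 equiv), NaH (2.4 equiv), THF/DMF, 0 °C to rt
Reagents that add atoms: [4-(benzyloxy)phenyl]methanol (compound 2, the second equivalent), OCc1ccc(OCc2ccccc2)cc1
Why: Twofold nucleophilic aromatic substitution (SNAr), in which each of the two fluorides ortho to the formyl group should be displaced by one equivalent of the benzylic alkoxide far faster than the para bromide.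

Step 2
Reactants: 3 4-bromo-2,6-bis(OBBn)benzaldehyde
Product: 4 rac-1-[4-bromo-2,6-bis(OBBn)phenyl]-2,2,2-trichloroethanol
Conditions: CHCl3, DBU, 0 °C to rt
Reagents that add atoms: chloroform, ClC(Cl)Cl
Why: Base-mediated addition of the trichloromethyl anion to the aldehyde should give the racemic carbinol, whose stereocentre disappears in the next step.

Step 3
Reactants: 4 rac-1-[4-bromo-2,6-bis(OBBn)phenyl]-2,2,2-trichloroethanol
Product: 5 [4-bromo-2,6-bis(OBBn)phenyl]acetic acid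
Conditions: NaBH4, NaOH, t-BuOH, 55 °C; aq. HCl work-up
Reagents that add atoms: sodium hydroxide, [Na+].[OH-]
Why: Jocic-type reductive homologation, in which the alkoxide closes to a gem-dichloroepoxide, borohydride opens it at the benzylic carbon and hydroxide hydrolyses the acyl chloride to the arylacetic acid.

Step 4
Reactants: 5 [4-bromo-2,6-bis(OBBn)phenyl]acetic acid
Product: 7 methyl [4-bromo-2,6-bis(OBBn)phenyl](diazo)acetate, via methyl arylacetate 6 (not isolated)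
Conditions: MeI, K2CO3, DMF, rt; then p-ABSA, DBU, rt
Reagents that add atoms: iodomethane, CI; 4-acetamidobenzenesulfonyl azide, CC(=O)Nc1ccc(cc1)S(=O)(=O)N=[N+]=[N-]
Why: Carboxylate O-alkylation followed by Regitz diazo transfer to the DBU enolate of the arylacetate should give the aryldiazoacetate in one flask.

Step 5
Reactants: 7 methyl [4-bromo-2,6-bis(OBBn)phenyl](diazo)acetate
Product: 8 methyl (2R,3S)-6-bromo-2-(4-OBn-phenyl)-4-OBBn-2,3-dihydrobenzofuran-3-carboxylate (cis)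
Conditions: Rh2(S-PTTL)4 (1 mol %), toluene, −60 °C
Reagents that add atoms: none
Why: Enantioselective intramolecular 1,5 C–H insertion of a rhodium donor/acceptor carbene into a benzylic ether C–H bond; the two ether arms are homotopic, the chiral carboxylate ligands choose the enantiotopic hydrogen (C2 set as R) and the concerted insertion gives the cis ester (C3 as S, erased later).

Step 6
Reactants: 8 methyl (2R,3S)-6-bromo-2-(4-OBn-phenyl)-4-OBBn-2,3-dihydrobenzofuran-3-carboxylate; 9 4-(benzyloxy)styrene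
Product: 10 methyl (2R,3S)-2-(4-OBn-phenyl)-4-OBBn-6-[(E)-4-OBn-styryl]-2,3-dihydrobenzofuran-3-carboxylate
Conditions: Pd2(dba)3, P(t-Bu)3·HBF4, Cy2NMe, 1,4-dioxane, 40 °C
Reagents that add atoms: none
Why: Mizoroki–Heck reaction, in which syn insertion and syn β-hydride elimination should give the E-stilbene while the hindered amine base leaves the epimerisable ester alone.

Step 7
Reactants: 10 methyl (2R,3S)-2-(4-OBn-phenyl)-4-OBBn-6-[(E)-4-OBn-styryl]-2,3-dihydrobenzofuran-3-carboxylate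
Product: 11 (2R,3S)-2-(4-OBn-phenyl)-4-OBBn-6-[(E)-4-OBn-styryl]-2,3-dihydrobenzofuran-3-carboxylic acid
Conditions: Me3SnOH, ClCH2CH2Cl, 80 °C; aq. HCl wash
Reagents that add atoms: trimethyltin hydroxide, C[Sn](C)(C)O
Why: Tin hydroxide-mediated ester hydrolysis under near-neutral conditions, chosen to avoid the C3 enolate and with it a retro-oxa-Michael ring opening that would endanger C2.

Step 8
Reactants: 7 methyl [4-bromo-2,6-bis(OBBn)phenyl](diazo)acetate
Product: 12 methyl (2S,3R)-6-bromo-2-(4-OBn-phenyl)-4-OBBn-2,3-dihydrobenzofuran-3-carboxylate (cis, enantiomer of 8)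
Conditions: Rh2(R-PTTL)4 (1 mol %), toluene, −60 °C
Reagents that add atoms: none
Why: The same rhodium carbene 1,5 C–H insertion with the mirror-image catalyst should set C2 as S and give the cis ester (C3 as R, erased later).

Step 9
Reactants: 12 methyl (2S,3R)-6-bromo-2-(4-OBn-phenyl)-4-OBBn-2,3-dihydrobenzofuran-3-carboxylate
Product: 13 (2S,3R)-6-bromo-2-(4-OBn-phenyl)-4-OBBn-2,3-dihydrobenzofuran-3-carboxylic acid
Conditions: Me3SnOH, ClCH2CH2Cl, 80 °C; aq. HCl wash
Reagents that add atoms: trimethyltin hydroxide, C[Sn](C)(C)O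
Why: Tin hydroxide-mediated ester hydrolysis, which should leave C2 and the aryl bromide untouched.

Step 10
Reactants: 13 (2S,3R)-6-bromo-2-(4-OBn-phenyl)-4-OBBn-2,3-dihydrobenzofuran-3-carboxylic acid; 14 1,3-bis(benzyloxy)-5-bromobenzene
Product: 18 (2S,3S)-6-bromo-2-(4-OBn-phenyl)-3-[3,5-bis(OBn)phenyl]-4-OBBn-2,3-dihydrobenzofuran (trans), via phthalimide ester 15 (not isolated), via Grignard reagent 16 (not isolated), via arylzinc chloride 17 (not isolated)
Conditions: N-hydroxyphthalimide, DIC, DMAP (cat.), CH2Cl2, rt, then evaporation; separately 14, Mg, THF, then ZnCl2; Fe(acac)3, dppBz, THF/toluene, rt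
Reagents that add atoms: none
Why: Iron-catalysed decarboxylative Negishi-type arylation of a redox-active ester, in which the planar C3 radical should be arylated anti to the C2 aryl group (C3 set as S, trans) and the iron–bisphosphine catalyst should not insert into the unactivated aryl bromide.

Step 11
Reactants: 11 (2R,3S)-2-(4-OBn-phenyl)-4-OBBn-6-[(E)-4-OBn-styryl]-2,3-dihydrobenzofuran-3-carboxylic acid; 18 (2S,3S)-6-bromo-2-(4-OBn-phenyl)-3-[3,5-bis(OBn)phenyl]-4-OBBn-2,3-dihydrobenzofuran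
Product: 22 heptakis-protected trimer (2R,3R)-2-(4-OBn-phenyl)-3-{(2S,3S)-2-(4-OBn-phenyl)-3-[3,5-bis(OBn)phenyl]-4-OBBn-2,3-dihydrobenzofuran-6-yl}-4-OBBn-6-[(E)-4-OBn-styryl]-2,3-dihydrobenzofuran, via phthalimide ester 19 (not isolated), via aryllithium 20 (not isolated), via arylzinc chloride 21 (not isolated)
Conditions: N-hydroxyphthalimide, DIC, DMAP (cat.), CH2Cl2, rt, then evaporation; separately 18, n-BuLi, THF, −78 °C, then ZnCl2; NiCl2·glyme, dtbbpy, THF/DMF, rt
Reagents that add atoms: none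
Why: Nickel-catalysed decarboxylative Negishi-type arylation of a redox-active ester: an aryl–nickel species formed by transmetalation from 21 reduces 19 by single-electron transfer, the ester fragments to CO2, phthalimide anion and the benzylic C3 radical, and the radical is captured at nickel and released by C(sp3)–C(sp2) reductive elimination. The closest known reaction type is the coupling of N-hydroxyphthalimide esters of secondary and benzylic acids with arylzinc halides under NiCl2·glyme and a bipyridine ligand. No ring is closed. The new C3 stereocentre (R) is controlled by the neighbouring C2 centre: the planar radical in the five-membered ring is arylated on the face opposite the C2 4-(benzyloxy)phenyl group, so the cis acid, its trans epimer or any mixture should give the same trans-(2R,3R) product. The step needs chemoselectivity for the activated ester over the stilbene and the benzylic ethers, and facial selectivity at C3; the first rests on radical capture at nickel being much faster than addition to a 1,2-disubstituted alkene, the second on the C2 aryl group, which leaves only the anti face open.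

Step 12
Reactants: 22 heptakis-protected trimer
Product: 23 (2R,3R)-3-[(2S,3S)-3-(3,5-dihydroxyphenyl)-4-hydroxy-2-(4-hydroxyphenyl)-2,3-dihydrobenzofuran-6-yl]-2-(4-hydroxyphenyl)-6-[(E)-4-hydroxystyryl]-2,3-dihydrobenzofuran-4-ol (target)
Conditions: BCl3, C6HMe5, CH2Cl2, −78 °C; MeOH quench
Reagents that add atoms: none
Why: Lewis-acid debenzylation with pentamethylbenzene as a non-basic cation scavenger should cleave the five benzyl and two 4-(benzyloxy)benzyl ethers at low temperature without touching the stilbene or the four stereocentres.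

**Compound list**

1 | 4-bromo-2,6-difluorobenzaldehyde | O=Cc1c(F)cc(Br)cc1F | starting material
2 | [4-(benzyloxy)phenyl]methanol | OCc1ccc(OCc2ccccc2)cc1 | starting material
3 | 4-bromo-2,6-bis{[4-(benzyloxy)phenyl]methoxy}benzaldehyde | O=Cc1c(OCc2ccc(OCc3ccccc3)cc2)cc(Br)cc1OCc1ccc(OCc2ccccc2)cc1 | intermediate
4 | rac-1-(4-bromo-2,6-bis{[4-(benzyloxy)phenyl]methoxy}phenyl)-2,2,2-trichloroethan-1-ol | OC(c1c(OCc2ccc(OCc3ccccc3)cc2)cc(Br)cc1OCc1ccc(OCc2ccccc2)cc1)C(Cl)(Cl)Cl | intermediate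
5 | 2-(4-bromo-2,6-bis{[4-(benzyloxy)phenyl]methoxy}phenyl)acetic acid | OC(=O)Cc1c(OCc2ccc(OCc3ccccc3)cc2)cc(Br)cc1OCc1ccc(OCc2ccccc2)cc1 | intermediate
6 | methyl 2-(4-bromo-2,6-bis{[4-(benzyloxy)phenyl]methoxy}phenyl)acetate | COC(=O)Cc1c(OCc2ccc(OCc3ccccc3)cc2)cc(Br)cc1OCc1ccc(OCc2ccccc2)cc1 | intermediate
7 | methyl 2-(4-bromo-2,6-bis{[4-(benzyloxy)phenyl]methoxy}phenyl)-2-diazoacetate | COC(=O)C(=[N+]=[N-])c1c(OCc2ccc(OCc3ccccc3)cc2)cc(Br)cc1OCc1ccc(OCc2ccccc2)cc1 | intermediate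
8 | methyl (2R,3S)-6-bromo-2-[4-(benzyloxy)phenyl]-4-{[4-(benzyloxy)phenyl]methoxy}-2,3-dihydro-1-benzofuran-3-carboxylate (cis) | Brc1cc(OCc2ccc(OCc3ccccc3)cc2)c2c(c1)O[C@@H](c1ccc(OCc3ccccc3)cc1)[C@H]2C(=O)OC | intermediate
9 | 1-(benzyloxy)-4-ethenylbenzene (4-benzyloxystyrene) | C=Cc1ccc(OCc2ccccc2)cc1 | starting material
10 | methyl (2R,3S)-2-[4-(benzyloxy)phenyl]-4-{[4-(benzyloxy)phenyl]methoxy}-6-{(E)-2-[4-(benzyloxy)phenyl]ethenyl}-2,3-dihydro-1-benzofuran-3-carboxylate | C(Oc1ccc(/C=C/c2cc(OCc3ccc(OCc4ccccc4)cc3)c3c(c2)O[C@@H](c2ccc(OCc4ccccc4)cc2)[C@H]3C(=O)OC)cc1)c1ccccc1 | intermediate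
11 | (2R,3S)-2-[4-(benzyloxy)phenyl]-4-{[4-(benzyloxy)phenyl]methoxy}-6-{(E)-2-[4-(benzyloxy)phenyl]ethenyl}-2,3-dihydro-1-benzofuran-3-carboxylic acid | C(Oc1ccc(/C=C/c2cc(OCc3ccc(OCc4ccccc4)cc3)c3c(c2)O[C@@H](c2ccc(OCc4ccccc4)cc2)[C@H]3C(=O)O)cc1)c1ccccc1 | intermediate
12 | methyl (2S,3R)-6-bromo-2-[4-(benzyloxy)phenyl]-4-{[4-(benzyloxy)phenyl]methoxy}-2,3-dihydro-1-benzofuran-3-carboxylate (cis) | Brc1cc(OCc2ccc(OCc3ccccc3)cc2)c2c(c1)O[C@H](c1ccc(OCc3ccccc3)cc1)[C@@H]2C(=O)OC | intermediate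
13 | (2S,3R)-6-bromo-2-[4-(benzyloxy)phenyl]-4-{[4-(benzyloxy)phenyl]methoxy}-2,3-dihydro-1-benzofuran-3-carboxylic acid | Brc1cc(OCc2ccc(OCc3ccccc3)cc2)c2c(c1)O[C@H](c1ccc(OCc3ccccc3)cc1)[C@@H]2C(=O)O | intermediate
14 | 1,3-bis(benzyloxy)-5-bromobenzene | Brc1cc(OCc2ccccc2)cc(OCc2ccccc2)c1 | starting material
15 | 1,3-dioxoisoindolin-2-yl ester of 13 | Brc1cc(OCc2ccc(OCc3ccccc3)cc2)c2c(c1)O[C@H](c1ccc(OCc3ccccc3)cc1)[C@@H]2C(=O)ON1C(=O)c2ccccc2C1=O | intermediate
16 | [3,5-bis(benzyloxy)phenyl]magnesium bromide | Br[Mg]c1cc(OCc2ccccc2)cc(OCc2ccccc2)c1 | intermediate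
17 | [3,5-bis(benzyloxy)phenyl]zinc chloride | Cl[Zn]c1cc(OCc2ccccc2)cc(OCc2ccccc2)c1 | intermediate
18 | (2S,3S)-6-bromo-2-[4-(benzyloxy)phenyl]-3-[3,5-bis(benzyloxy)phenyl]-4-{[4-(benzyloxy)phenyl]methoxy}-2,3-dihydro-1-benzofuran (trans) | Brc1cc(OCc2ccc(OCc3ccccc3)cc2)c2c(c1)O[C@H](c1ccc(OCc3ccccc3)cc1)[C@H]2c1cc(OCc2ccccc2)cc(OCc2ccccc2)c1 | intermediate
19 | 1,3-dioxoisoindolin-2-yl ester of 11 | C(Oc1ccc(/C=C/c2cc(OCc3ccc(OCc4ccccc4)cc3)c3c(c2)O[C@@H](c2ccc(OCc4ccccc4)cc2)[C@H]3C(=O)ON2C(=O)c3ccccc3C2=O)cc1)c1ccccc1 | intermediate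
20 | 6-lithio analogue of 18 | [Li]c1cc(OCc2ccc(OCc3ccccc3)cc2)c2c(c1)O[C@H](c1ccc(OCc3ccccc3)cc1)[C@H]2c1cc(OCc2ccccc2)cc(OCc2ccccc2)c1 | intermediate
21 | 6-(chlorozincio) analogue of 18 | Cl[Zn]c1cc(OCc2ccc(OCc3ccccc3)cc2)c2c(c1)O[C@H](c1ccc(OCc3ccccc3)cc1)[C@H]2c1cc(OCc2ccccc2)cc(OCc2ccccc2)c1 | intermediate
22 | (2R,3R)-2-[4-(benzyloxy)phenyl]-3-{(2S,3S)-2-[4-(benzyloxy)phenyl]-3-[3,5-bis(benzyloxy)phenyl]-4-{[4-(benzyloxy)phenyl]methoxy}-2,3-dihydro-1-benzofuran-6-yl}-4-{[4-(benzyloxy)phenyl]methoxy}-6-{(E)-2-[4-(benzyloxy)phenyl]ethenyl}-2,3-dihydro-1-benzofuran | C(Oc1ccc(/C=C/c2cc(OCc3ccc(OCc4ccccc4)cc3)c3c(c2)O[C@@H](c2ccc(OCc4ccccc4)cc2)[C@@H]3c2cc(OCc3ccc(OCc4ccccc4)cc3)c3c(c2)O[C@H](c2ccc(OCc4ccccc4)cc2)[C@H]3c2cc(OCc3ccccc3)cc(OCc3ccccc3)c2)cc1)c1ccccc1 | intermediate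
23 | (2R,3R)-3-[(2S,3S)-3-(3,5-dihydroxyphenyl)-4-hydroxy-2-(4-hydroxyphenyl)-2,3-dihydro-1-benzofuran-6-yl]-2-(4-hydroxyphenyl)-6-[(E)-2-(4-hydroxyphenyl)ethenyl]-2,3-dihydro-1-benzofuran-4-ol | Oc1ccc(/C=C/c2cc(O)c3c(c2)O[C@@H](c2ccc(O)cc2)[C@@H]3c2cc(O)c3c(c2)O[C@H](c2ccc(O)cc2)[C@H]3c2cc(O)cc(O)c2)cc1 | target

**Count.** Total: 12 steps. Longest linear sequence: 9 steps (1–4, then 8–10 or 5–7, then 11–12).

**Steps most likely to fail**

Step 11. The C3 radical is flanked by the C2 aryl group and the C4 ether and may be captured too slowly at nickel. It would then be oxidised and lose the C2 hydrogen, aromatising the furan ring, or be reduced, while the valuable arylzinc homocouples. The fallback is a polar union followed by a donor/donor carbene C–H insertion, setting out from 3 and 18. Heck reaction of 3 with 9 gives the stilbene aldehyde F1. Aryllithium 20 (from 18 and n-BuLi) adds to F1 to give, after NH4Cl quench, the diaryl carbinol F2, forming the same carbon–carbon bond. Dess–Martin oxidation gives the diaryl ketone F3, and hydrazine gives the hydrazone F4. MnO2 gives the diaryldiazomethane F5, which inserts into a benzylic C–H bond of one of the two equivalent OBBn arms under the appropriate antipode of dirhodium tetrakis[1-adamantyl(N-phthalimido)acetate], Rh2(PTAD)4. This gives the cis-2,3-diaryl dihydrobenzofuran F6 with C3 set as R by the catalyst. Brief treatment with BF3·OEt2 in CH2Cl2 at −40 °C epimerises C2 through reversible ionisation of the C2–O bond to the trans isomer, which is 22, where the fallback rejoins the route.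

Step 10. The low-valent catalyst may insert into the aryl bromide that has to survive, giving biaryl and oligomers, or the arylzinc may homocouple before the benzylic radical is captured. The fallback masks the handle as a boronate and sets out from 12. Miyaura borylation (Pd(dppf)Cl2, B2pin2, KOAc) gives the pinacol boronate ester F7, and Me3SnOH gives the boronate acid F8. Its N-hydroxyphthalimide ester F9 is coupled with arylzinc chloride 17 under NiCl2·glyme and dtbbpy, with no halide now present, to give the trans boronate F10. NaIO4 and NH4OAc free the boronic acid F11. F11 is coupled with 19 in the boronic-acid variant of the decarboxylative arylation (NiCl2·6H2O, bathophenanthroline, Et3N, 1,4-dioxane/DMF, 75 °C) to give 22, where the fallback rejoins the route.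

Step 5 (and its mirror image, step 8). The di-ortho-substituted aryl ring is twisted out of conjugation with the carbene carbon, so enantiofacial discrimination by the chiral carboxylates may be poor and the carbene may dimerise. The fallback uses the fact that both antipodes of the bromo ester are needed and sets out from 7. Cyclisation with achiral Rh2(OAc)4 in CH2Cl2 gives the racemic cis ester F12. Preparative chromatography on a chiral stationary phase separates the enantiomers, which are 8 and 12, where the fallback rejoins the route with nothing discarded.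

**Further compounds**

F1 | step 11 | 2,6-bis{[4-(benzyloxy)phenyl]methoxy}-4-{(E)-2-[4-(benzyloxy)phenyl]ethenyl}benzaldehyde | O=Cc1c(OCc2ccc(OCc3ccccc3)cc2)cc(/C=C/c2ccc(OCc3ccccc3)cc2)cc1OCc1ccc(OCc2ccccc2)cc1
F2 | step 11 | diaryl carbinol from 20 and F1 (carbinol epimers) | OC(c1c(OCc2ccc(OCc3ccccc3)cc2)cc(/C=C/c2ccc(OCc3ccccc3)cc2)cc1OCc1ccc(OCc2ccccc2)cc1)c1cc(OCc2ccc(OCc3ccccc3)cc2)c2c(c1)O[C@H](c1ccc(OCc3ccccc3)cc1)[C@H]2c1cc(OCc2ccccc2)cc(OCc2ccccc2)c1
F3 | step 11 | diaryl ketone from F2 | O=C(c1c(OCc2ccc(OCc3ccccc3)cc2)cc(/C=C/c2ccc(OCc3ccccc3)cc2)cc1OCc1ccc(OCc2ccccc2)cc1)c1cc(OCc2ccc(OCc3ccccc3)cc2)c2c(c1)O[C@H](c1ccc(OCc3ccccc3)cc1)[C@H]2c1cc(OCc2ccccc2)cc(OCc2ccccc2)c1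
F4 | step 11 | hydrazone of F3 | NN=C(c1c(OCc2ccc(OCc3ccccc3)cc2)cc(/C=C/c2ccc(OCc3ccccc3)cc2)cc1OCc1ccc(OCc2ccccc2)cc1)c1cc(OCc2ccc(OCc3ccccc3)cc2)c2c(c1)O[C@H](c1ccc(OCc3ccccc3)cc1)[C@H]2c1cc(OCc2ccccc2)cc(OCc2ccccc2)c1
F5 | step 11 | diaryldiazomethane from F4 | [N-]=[N+]=C(c1c(OCc2ccc(OCc3ccccc3)cc2)cc(/C=C/c2ccc(OCc3ccccc3)cc2)cc1OCc1ccc(OCc2ccccc2)cc1)c1cc(OCc2ccc(OCc3ccccc3)cc2)c2c(c1)O[C@H](c1ccc(OCc3ccccc3)cc1)[C@H]2c1cc(OCc2ccccc2)cc(OCc2ccccc2)c1
F6 | step 11 | (2S,3R)-cis C2 epimer of 22 | C(Oc1ccc(/C=C/c2cc(OCc3ccc(OCc4ccccc4)cc3)c3c(c2)O[C@H](c2ccc(OCc4ccccc4)cc2)[C@@H]3c2cc(OCc3ccc(OCc4ccccc4)cc3)c3c(c2)O[C@H](c2ccc(OCc4ccccc4)cc2)[C@H]3c2cc(OCc3ccccc3)cc(OCc3ccccc3)c2)cc1)c1ccccc1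
F7 | step 10 | methyl (2S,3R)-2-[4-(benzyloxy)phenyl]-4-{[4-(benzyloxy)phenyl]methoxy}-6-(4,4,5,5-tetramethyl-1,3,2-dioxaborolan-2-yl)-2,3-dihydro-1-benzofuran-3-carboxylate | CC1(C)OB(OC1(C)C)c1cc(OCc2ccc(OCc3ccccc3)cc2)c2c(c1)O[C@H](c1ccc(OCc3ccccc3)cc1)[C@@H]2C(=O)OC
F8 | step 10 | carboxylic acid from F7 | CC1(C)OB(OC1(C)C)c1cc(OCc2ccc(OCc3ccccc3)cc2)c2c(c1)O[C@H](c1ccc(OCc3ccccc3)cc1)[C@@H]2C(=O)O
F9 | step 10 | 1,3-dioxoisoindolin-2-yl ester of F8 | CC1(C)OB(OC1(C)C)c1cc(OCc2ccc(OCc3ccccc3)cc2)c2c(c1)O[C@H](c1ccc(OCc3ccccc3)cc1)[C@@H]2C(=O)ON1C(=O)c2ccccc2C1=O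
F10 | step 10 | (2S,3S)-trans 6-(pinacolboryl) analogue of 18 | CC1(C)OB(OC1(C)C)c1cc(OCc2ccc(OCc3ccccc3)cc2)c2c(c1)O[C@H](c1ccc(OCc3ccccc3)cc1)[C@H]2c1cc(OCc2ccccc2)cc(OCc2ccccc2)c1
F11 | step 10 | (2S,3S)-trans 6-boronic acid analogue of 18 | OB(O)c1cc(OCc2ccc(OCc3ccccc3)cc2)c2c(c1)O[C@H](c1ccc(OCc3ccccc3)cc1)[C@H]2c1cc(OCc2ccccc2)cc(OCc2ccccc2)c1
F12 | step 5 | racemic methyl cis-6-bromo-2-[4-(benzyloxy)phenyl]-4-{[4-(benzyloxy)phenyl]methoxy}-2,3-dihydro-1-benzofuran-3-carboxylate (8 and 12 in equal amounts) | Brc1cc(OCc2ccc(OCc3ccccc3)cc2)c2c(c1)O[C@@H](c1ccc(OCc3ccccc3)cc1)[C@H]2C(=O)OC.Brc1cc(OCc2ccc(OCc3ccccc3)cc2)c2c(c1)O[C@H](c1ccc(OCc3ccccc3)cc1)[C@@H]2C(=O)OC
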